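**Strategy.** The six-membered ring is cut at C2–C3 and C4–C5 (C1 bears the CH2OH carbon C7, C6 is the ketone). The C5–C6–C1–C2 unit, with C7 and the C6 oxygen, comes from a 2-silyloxy-3-(silyloxymethyl)butadiene. The C3–C4 unit, with the isopropyl group, comes from (E)-5-methylhex-3-en-2-one, whose acetyl group stands in for the C3 oxygen. One catalytic enantioselective Diels–Alder reaction closes the only carbocycle, sets C4 absolutely and C3 relative to it, and leaves a C6 enol ether ready for the C1=C2 enone. The diene carries a bulky triisopropylsilyl enol ether and a TBS-protected C7 hydroxyl so that it tolerates the acidic catalyst.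

Key step: step 4

Remark on the chemistry: ring atoms are numbered C1 (bears C7), C2 (=CH), C3 (angelate), C4 (isopropyl), C5 (epoxy ester), C6 (ketone) throughout. The sense of induction in step 4 is assigned from the accepted α-C–H···O binding model of the catalyst, not from a measured result.

**Step 1**
Reactants: 1 methyl vinyl ketone; 2 paraformaldehyde
Product: 3 3-(hydroxymethyl)but-3-en-2-one
Conditions: paraformaldehyde cracked in H2O (cat. H3PO4, 80 °C); then DABCO (10 mol%), THF/H2O, rt
Reagents that add atoms: none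
Why: Morita–Baylis–Hillman reaction, in which DABCO adds to the enone, the enolate is hydroxymethylated by formaldehyde and the amine is expelled; no stereocentre is formed.

**Step 2**
Reactants: 3 3-(hydroxymethyl)but-3-en-2-one
Product: 4 3-(tert-butyldimethylsilyloxymethyl)but-3-en-2-one
Conditions: TBSCl, imidazole, CH2Cl2, 0 °C to rt
Reagents that add atoms: tert-butyldimethylsilyl chloride, CC(C)(C)[Si](C)(C)Cl
Why: Standard imidazole-promoted silylation of a primary allylic alcohol; the TBS ether should last until the final fluoride treatment.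

**Step 3**
Reactants: 4 3-(tert-butyldimethylsilyloxymethyl)but-3-en-2-one
Product: 5 3-(tert-butyldimethylsilyloxymethyl)-2-(triisopropylsilyloxy)buta-1,3-diene
Conditions: TIPSOTf, Et3N, Et2O, 0 °C
Reagents that add atoms: triisopropylsilyl trifluoromethanesulfonate, CC(C)[Si](OS(=O)(=O)C(F)(F)F)(C(C)C)C(C)C
Why: Soft enolisation (silyl triflate/amine) can only take place at the methyl group and gives the cross-conjugated 2-silyloxydiene, whose bulky silyl group resists the acid of step 4.

**Step 4**
Reactants: 5 3-(tert-butyldimethylsilyloxymethyl)-2-(triisopropylsilyloxy)buta-1,3-diene; 6 (E)-5-methylhex-3-en-2-one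
Product: 7 1-[(1S,6R)-3-(tert-butyldimethylsilyloxymethyl)-6-isopropyl-4-(triisopropylsilyloxy)cyclohex-3-en-1-yl]ethanone (acetyl and isopropyl trans)
Conditions: (S)-3,3-diphenyl-1-(o-tolyl)tetrahydro-1H,3H-pyrrolo[1,2-c][1,3,2]oxazaborole (20 mol%), HNTf2 (18 mol%), CH2Cl2, −78 to −40 °C; Et3N quench
Reagents that add atoms: none
Why: The protonated oxazaborolidine binds the enone oxygen on the lone pair syn to the vinyl group (s-trans enone, α-C–H···O contact to the ring oxygen) and lowers the LUMO; the diene then adds in a concerted, asynchronous, suprafacial [4+2] cycloaddition in which the C4–C5 bond (enol ether terminus to the enone β-carbon) runs ahead of C2–C3. The closest known reaction type is the oxazaborolidinium-catalysed Diels–Alder reaction of 2-silyloxybutadienes with α,β-unsaturated ketones and esters. The six-membered carbocycle is closed by this intermolecular 4π+2π union, both σ bonds forming on one face of each partner. C4 is set by the catalyst, whose phenyl group covers one face of the bound enone so that with the (S)-catalyst the diene should reach the Si face of the acetyl-bearing carbon; C3 follows from the E geometry, which is carried over as the trans acetyl/isopropyl pair. The step needs para regioselectivity and survival of the enol ether: the first is secured by the dominant donor effect of the 2-silyloxy group (largest HOMO coefficient at C5), the second by the triisopropylsilyl group, and the unsubstituted diene termini leave no endo/exo issue.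

**Step 5**
Reactants: 7 the cycloadduct
Product: 9 (4R,5R)-4-acetyl-2-(tert-butyldimethylsilyloxymethyl)-5-isopropylcyclohex-2-en-1-one, via alpha-phenylselanyl ketone 8 (not isolated)
Conditions: PhSeCl, CH2Cl2, −78 to 0 °C; then pyridine, 30% H2O2, 0 °C to rt
Reagents that add atoms: none
Why: Selenenylation of the silyl enol ether at C1 followed by selenoxide syn-elimination, which should go toward C2 and not toward the oxygen-bearing C7 because selenoxides avoid forming enol ethers; C3 and C4 are not involved (C3 may equilibrate, but trans is the favoured arrangement).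

**Step 6**
Reactants: 9 the acetyl enone
Product: 10 (1R,6R)-3-(tert-butyldimethylsilyloxymethyl)-6-isopropyl-4-oxocyclohex-2-en-1-yl acetate
Conditions: mCPBA, NaHCO3, CH2Cl2, 0 °C to rt
Reagents that add atoms: 3-chloroperoxybenzoic acid, O=C(OO)c1cccc(Cl)c1
Why: Baeyer–Villiger oxidation, in which the secondary ring carbon C3 migrates in preference to methyl with retention; the conjugated ring ketone and the electron-poor C1=C2 bond should react far more slowly with the buffered peracid.

**Step 7**
Reactants: 10 the C3 acetate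
Product: 11 (4R,5R)-2-(tert-butyldimethylsilyloxymethyl)-4-hydroxy-5-isopropylcyclohex-2-en-1-one
Conditions: K2CO3 (0.3 equiv), MeOH, 0 °C
Reagents that add atoms: none
Why: Base-catalysed transesterification (methanolysis) of the secondary acetate under cold, short conditions that should spare the silyl ether and the enone; C3 keeps its configuration.

**Step 8**
Reactants: 11 the trans C3 alcohol; 12 angelic acid
Product: 13 (1S,6R)-3-(tert-butyldimethylsilyloxymethyl)-6-isopropyl-4-oxocyclohex-2-en-1-yl (Z)-2-methylbut-2-enoate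
Conditions: PPh3, DIAD, toluene, 0 °C to rt
Reagents that add atoms: none
Why: Mitsunobu esterification, in which the angelate anion displaces the oxyphosphonium group at C3 by SN2 with inversion to give the 3,4-cis ester; using the carboxylate as nucleophile avoids the Z-to-E isomerisation that acyl activation of angelic acid can cause.

**Step 9**
Reactants: 13 the angelate enone
Product: 14 (1S,6S)-3-(tert-butyldimethylsilyloxymethyl)-6-isopropyl-4-(trimethylsilyloxy)cyclohexa-2,4-dien-1-yl (Z)-2-methylbut-2-enoate
Conditions: LiN(SiMe3)2, Me3SiCl, THF, −78 °C; pentane, filtration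
Reagents that add atoms: chlorotrimethylsilane, C[Si](C)(C)Cl
Why: Kinetic α′-enolisation of the enone at C5 by a hindered amide base with in situ silylation gives the cross-conjugated silyl dienol ether; the angelate has no α-hydrogen and should be left alone at this temperature.

**Step 10**
Reactants: 14 the silyl dienol ether
Product: 17 (1R,5S,6S)-3-(tert-butyldimethylsilyloxymethyl)-5-hydroxy-6-isopropyl-4-oxocyclohex-2-en-1-yl (Z)-2-methylbut-2-enoate, via silyloxy epoxide 15 (not isolated), via alpha-silyloxy ketone 16 (not isolated)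
Conditions: mCPBA, NaHCO3, CH2Cl2, −20 °C; then AcOH/THF/H2O, 0 °C
Reagents that add atoms: 3-chloroperoxybenzoic acid, O=C(OO)c1cccc(Cl)c1
Why: Rubottom oxidation, in which the peracid epoxidises the electron-rich C5=C6 enol ether from the face opposite the C4 isopropyl and C3 acyloxy groups; ring opening with 1,4-silyl shift and mild acid then give the 4,5-trans α-hydroxy ketone.

**Step 11**
Reactants: 12 angelic acid
Product: 18 (Z)-2-methylbut-2-en-1-ol
Conditions: LiAlH4, Et2O, 0 °C to rt
Reagents that add atoms: none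
Why: Hydride 1,2-reduction of the unsaturated acid to the allylic alcohol; the Z double bond is not touched.

**Step 12**
Reactants: 18 (Z)-2-methylbut-2-en-1-ol
Product: 19 [(2S,3R)-2,3-dimethyloxiran-2-yl]methanol
Conditions: Ti(OiPr)4, L-(+)-diethyl tartrate, t-BuOOH, 4 Å MS, CH2Cl2, −20 °C
Reagents that add atoms: tert-butyl hydroperoxide, CC(C)(C)OO
Why: Sharpless asymmetric epoxidation, in which the L-(+)-tartrate complex delivers oxygen to the face that gives the (2S) centre; the cis relation of CH2OH and the C3 methyl follows from the Z alkene.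

**Step 13**
Reactants: 19 the epoxy alcohol
Product: 20 (2R,3R)-2,3-dimethyloxirane-2-carboxylic acid
Conditions: RuCl3·xH2O (2 mol%), NaIO4, MeCN/EtOAc/H2O, rt
Reagents that add atoms: water, O
Why: Ruthenium tetroxide oxidation (catalytic RuCl3, NaIO4) of the primary alcohol to the acid; the quaternary C2 and C3 cannot epimerise, and the descriptor at C2 changes only because of the priority rules.

**Step 14**
Reactants: 17 the C5 alcohol; 20 the epoxy acid
Product: 22 (1R,5S,6R)-3-(tert-butyldimethylsilyloxymethyl)-5-[(2R,3R)-2,3-dimethyloxirane-2-carbonyloxy]-6-isopropyl-4-oxocyclohex-2-en-1-yl (Z)-2-methylbut-2-enoate, via mixed anhydride 21 (not isolated)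
Conditions: 2,4,6-trichlorobenzoyl chloride, Et3N, toluene, rt; then 17, DMAP, rt
Reagents that add atoms: none
Why: Yamaguchi esterification through the mixed anhydride acylates the hindered C5 hydroxyl; the acid has no α-hydrogen, so its stereocentres are safe.

**Step 15**
Reactants: 22 the silyl-protected diester
Product: 23 CNP0293054.1, (1R,5S,6R)-5-[(2R,3R)-2,3-dimethyloxirane-2-carbonyloxy]-3-(hydroxymethyl)-6-isopropyl-4-oxocyclohex-2-en-1-yl (Z)-2-methylbut-2-enoate
Conditions: HF·pyridine, pyridine, THF, 0 °C to rt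
Reagents that add atoms: none
Why: Fluoride-mediated desilylation of the primary TBS ether under buffered conditions that should spare both esters, the epoxide and the α-acyloxy ketone.

**Compound list**
1 | methyl vinyl ketone | CC(=O)C=C | starting material
2 | paraformaldehyde (formaldehyde) | C=O | starting material
3 | 3-(hydroxymethyl)but-3-en-2-one | CC(=O)C(=C)CO | intermediate
4 | 3-(tert-butyldimethylsilyloxymethyl)but-3-en-2-one | CC(=O)C(=C)CO[Si](C)(C)C(C)(C)C | intermediate
5 | 3-(tert-butyldimethylsilyloxymethyl)-2-(triisopropylsilyloxy)buta-1,3-diene | C=C(O[Si](C(C)C)(C(C)C)C(C)C)C(=C)CO[Si](C)(C)C(C)(C)C | intermediate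
6 | (E)-5-methylhex-3-en-2-one | CC(=O)/C=C/C(C)C | starting material
7 | 1-[(1S,6R)-3-(tert-butyldimethylsilyloxymethyl)-6-isopropyl-4-(triisopropylsilyloxy)cyclohex-3-en-1-yl]ethanone | CC(=O)[C@H]1CC(CO[Si](C)(C)C(C)(C)C)=C(O[Si](C(C)C)(C(C)C)C(C)C)C[C@@H]1C(C)C | intermediate
8 | (4S,5R)-4-acetyl-2-(tert-butyldimethylsilyloxymethyl)-5-isopropyl-2-(phenylselanyl)cyclohexan-1-one (both C2 epimers) | CC(=O)[C@H]1CC(CO[Si](C)(C)C(C)(C)C)([Se]c2ccccc2)C(=O)C[C@@H]1C(C)C | intermediate
9 | (4R,5R)-4-acetyl-2-(tert-butyldimethylsilyloxymethyl)-5-isopropylcyclohex-2-en-1-one | CC(=O)[C@H]1C=C(CO[Si](C)(C)C(C)(C)C)C(=O)C[C@@H]1C(C)C | intermediate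
10 | (1R,6R)-3-(tert-butyldimethylsilyloxymethyl)-6-isopropyl-4-oxocyclohex-2-en-1-yl acetate | CC(=O)O[C@H]1C=C(CO[Si](C)(C)C(C)(C)C)C(=O)C[C@@H]1C(C)C | intermediate
11 | (4R,5R)-2-(tert-butyldimethylsilyloxymethyl)-4-hydroxy-5-isopropylcyclohex-2-en-1-one | O[C@H]1C=C(CO[Si](C)(C)C(C)(C)C)C(=O)C[C@@H]1C(C)C | intermediate
12 | angelic acid, (Z)-2-methylbut-2-enoic acid | C/C=C(/C)C(=O)O | starting material
13 | (1S,6R)-3-(tert-butyldimethylsilyloxymethyl)-6-isopropyl-4-oxocyclohex-2-en-1-yl (Z)-2-methylbut-2-enoate | C/C=C(/C)C(=O)O[C@@H]1C=C(CO[Si](C)(C)C(C)(C)C)C(=O)C[C@@H]1C(C)C | intermediate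
14 | (1S,6S)-3-(tert-butyldimethylsilyloxymethyl)-6-isopropyl-4-(trimethylsilyloxy)cyclohexa-2,4-dien-1-yl (Z)-2-methylbut-2-enoate | C/C=C(/C)C(=O)O[C@@H]1C=C(CO[Si](C)(C)C(C)(C)C)C(O[Si](C)(C)C)=C[C@@H]1C(C)C | intermediate
15 | C5–C6 silyloxy epoxide of 14, epoxide oxygen anti to isopropyl: 5-(tert-butyldimethylsilyloxymethyl)-2-isopropyl-6-(trimethylsilyloxy)-7-oxabicyclo[4.1.0]hept-4-en-3-yl (Z)-2-methylbut-2-enoate | C/C=C(/C)C(=O)O[C@@H]1C=C(CO[Si](C)(C)C(C)(C)C)[C@@]2(O[Si](C)(C)C)O[C@H]2[C@@H]1C(C)C | intermediate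
16 | (1R,5S,6R)-3-(tert-butyldimethylsilyloxymethyl)-6-isopropyl-4-oxo-5-(trimethylsilyloxy)cyclohex-2-en-1-yl (Z)-2-methylbut-2-enoate | C/C=C(/C)C(=O)O[C@@H]1C=C(CO[Si](C)(C)C(C)(C)C)C(=O)[C@@H](O[Si](C)(C)C)[C@@H]1C(C)C | intermediate
17 | (1R,5S,6S)-3-(tert-butyldimethylsilyloxymethyl)-5-hydroxy-6-isopropyl-4-oxocyclohex-2-en-1-yl (Z)-2-methylbut-2-enoate | C/C=C(/C)C(=O)O[C@@H]1C=C(CO[Si](C)(C)C(C)(C)C)C(=O)[C@@H](O)[C@@H]1C(C)C | intermediate
18 | (Z)-2-methylbut-2-en-1-ol | C/C=C(/C)CO | intermediate
19 | [(2S,3R)-2,3-dimethyloxiran-2-yl]methanol | OC[C@]1(C)O[C@@H]1C | intermediate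
20 | (2R,3R)-2,3-dimethyloxirane-2-carboxylic acid | OC(=O)[C@]1(C)O[C@@H]1C | intermediate
21 | (2R,3R)-2,3-dimethyloxirane-2-carboxylic 2,4,6-trichlorobenzoic anhydride | O=C(OC(=O)[C@]1(C)O[C@@H]1C)c2c(Cl)cc(Cl)cc2Cl | intermediate
22 | (1R,5S,6R)-3-(tert-butyldimethylsilyloxymethyl)-5-[(2R,3R)-2,3-dimethyloxirane-2-carbonyloxy]-6-isopropyl-4-oxocyclohex-2-en-1-yl (Z)-2-methylbut-2-enoate | C/C=C(/C)C(=O)O[C@@H]1C=C(CO[Si](C)(C)C(C)(C)C)C(=O)[C@@H](OC(=O)[C@]2(C)O[C@@H]2C)[C@@H]1C(C)C | intermediate
23 | CNP0293054.1 | C/C=C(/C)C(=O)O[C@@H]1C=C(CO)C(=O)[C@@H](OC(=O)[C@]2(C)O[C@@H]2C)[C@@H]1C(C)C | target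

**Step count.** Total: 15 steps. Longest linear sequence: 12 steps (steps 1–10, 14 and 15, from methyl vinyl ketone); steps 11–13 form the three-step side branch to the epoxy acid.

**Steps most likely to fail**

1. Step 4. The β-branched acyclic enone may add too slowly, silyl transfer in a stepwise Michael pathway may compete with ring closure, or facial discrimination may be insufficient. Fallback (auxiliary control in place of catalyst control), setting out from diene 5: (E)-4-methylpent-2-enoic acid is converted through its pivalic mixed anhydride and the lithiated auxiliary into (S)-4-benzyl-3-[(E)-4-methylpent-2-enoyl]oxazolidin-2-one F1. With Et2AlCl (1.4 equiv) in CH2Cl2 at −78 °C this chelated s-cis imide, whose benzyl group blocks one face, should add 5 on the same enone face as in step 4 to give (S)-4-benzyl-3-{[(1S,6R)-3-(tert-butyldimethylsilyloxymethyl)-6-isopropyl-4-(triisopropylsilyloxy)cyclohex-3-en-1-yl]carbonyl}oxazolidin-2-one F2. MeNH(OMe)·HCl with AlMe3 then gives (1S,6R)-3-(tert-butyldimethylsilyloxymethyl)-6-isopropyl-N-methoxy-N-methyl-4-(triisopropylsilyloxy)cyclohex-3-ene-1-carboxamide F3, and MeMgBr in THF at 0 °C converts it into ketone 7, where the route is rejoined.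

2. Step 8. The activated allylic alcohol may eliminate toward a dienone that aromatises, displacement syn to the neighbouring isopropyl group may be slow with the weakly acidic angelic acid, or the angelate may isomerise. Fallback (inversion and angelate introduction separated), setting out from alcohol 11: Mitsunobu reaction with the more acidic 4-nitrobenzoic acid (PPh3, DIAD, toluene) should give the inverted ester (1S,6R)-3-(tert-butyldimethylsilyloxymethyl)-6-isopropyl-4-oxocyclohex-2-en-1-yl 4-nitrobenzoate F4. K2CO3 in MeOH at 0 °C frees the cis alcohol (4S,5R)-2-(tert-butyldimethylsilyloxymethyl)-4-hydroxy-5-isopropylcyclohex-2-en-1-one F5. Acylation with retention by preformed angelic 2,4,6-trichlorobenzoic anhydride F6 (from 12, 2,4,6-trichlorobenzoyl chloride and Et3N; then F5, toluene, 80 °C) leads back to angelate 13.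

3. Step 5. Selenenylation of the hindered tetrasubstituted enol ether may be incomplete, the syn-elimination may turn toward C7, or the acidic C3–H of the product may be selenenylated. Fallback (Saegusa oxidation in place of selenoxide elimination), setting out from 7: stoichiometric Pd(OAc)2 in DMSO at rt to 40 °C should transfer the silyl group to acetate, form the oxa-π-allyl complex of divalent palladium and give enone 9 by β-hydride elimination toward C2, where the route is rejoined; no new compound is made (F0).

**Further compounds**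
F1 | step 4 | (S)-4-benzyl-3-[(E)-4-methylpent-2-enoyl]oxazolidin-2-one | CC(C)/C=C/C(=O)N1[C@@H](Cc2ccccc2)COC1=O
F2 | step 4 | (S)-4-benzyl-3-{[(1S,6R)-3-(tert-butyldimethylsilyloxymethyl)-6-isopropyl-4-(triisopropylsilyloxy)cyclohex-3-en-1-yl]carbonyl}oxazolidin-2-one | O=C([C@H]1CC(CO[Si](C)(C)C(C)(C)C)=C(O[Si](C(C)C)(C(C)C)C(C)C)C[C@@H]1C(C)C)N1[C@@H](Cc2ccccc2)COC1=O
F3 | step 4 | (1S,6R)-3-(tert-butyldimethylsilyloxymethyl)-6-isopropyl-N-methoxy-N-methyl-4-(triisopropylsilyloxy)cyclohex-3-ene-1-carboxamide | CON(C)C(=O)[C@H]1CC(CO[Si](C)(C)C(C)(C)C)=C(O[Si](C(C)C)(C(C)C)C(C)C)C[C@@H]1C(C)C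
F4 | step 8 | (1S,6R)-3-(tert-butyldimethylsilyloxymethyl)-6-isopropyl-4-oxocyclohex-2-en-1-yl 4-nitrobenzoate | O=C(O[C@@H]1C=C(CO[Si](C)(C)C(C)(C)C)C(=O)C[C@@H]1C(C)C)c2ccc(cc2)[N+](=O)[O-]
F5 | step 8 | (4S,5R)-2-(tert-butyldimethylsilyloxymethyl)-4-hydroxy-5-isopropylcyclohex-2-en-1-one | O[C@@H]1C=C(CO[Si](C)(C)C(C)(C)C)C(=O)C[C@@H]1C(C)C
F6 | step 8 | (Z)-2-methylbut-2-enoic 2,4,6-trichlorobenzoic anhydride | C/C=C(/C)C(=O)OC(=O)c1c(Cl)cc(Cl)cc1Cl
F0 | step 5 | none | none
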